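How far does the excess of right-handed substrate fall in midnight and in spring by 6.0 d, and does a gap above 2 percentage points remain between them? The earlier runs can be read for how fast the excess and the turnover fall.

| flask | left-handed substrate | right-handed substrate | partner | protic impurity | free catalyst | remark | time |
|---|---|---|---|---|---|---|---|
| birch | 0.38 M | 0.38 M | 0.50 M | 5 mM | 6.2 mM | run made earlier |  |
| elm | 0.25 M | 0.25 M | 0.50 M | 2.5 mM | 6.2 mM | run made earlier |  |
| midnight | 0.25 M | 0.25 M | 0.500 M | 5.00 mM | 6.2 mM |  | 6.0 d |
| spring | 0.25 M | 0.25 M | 0.500 M | 5.00 mM | 2.0 mM |  | 6.0 d |

- birch (time / h: right-handed substrate / %, left-handed substrate / %): 5.00: 48.0, 45.2; 10.0: 46.0, 43.6; 15.0: 44.0, 43.0; 20.0: 43.0, 41.6; 25.0: 42.2, 40.9; 30.0: 41.6, 39.5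
- elm (time / h: right-handed substrate / %, left-handed substrate / %): 5.00: 48.5, 43.3; 10.0: 45.3, 42.5; 15.0: 43.6, 42.5; 20.0: 41.9, 41.4; 25.0: 40.8, 40.0; 30.0: 40.8, 39.8

(each reading ± 0.5 percentage points)

- free catalyst is single-handed; left-handed substrate and right-handed substrate are mirror images of each other, charged as a racemate, each of them at the stated concentration
- an excess is the difference of the two amounts in percent of their sum
- an excess is below zero if the other one leads
- no earlier run changes the charge of free catalyst; that part of a forecast is a guess

- the flask that ends with the higher excess of right-handed substrate over left-handed substrate among what is left of the two, or "neither" when 2 percentage points or less lies between them (midnight / spring / neither)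
- excess of right-handed substrate over left-handed substrate among what is left of the two at the end, midnight
- excess of right-handed substrate over left-handed substrate among what is left of the two at the end, spring

The ladder starts at the fastest rung. By elm's first reading, after 5.00 h, the single-handed catalyst has taken the left-handed substrate ahead, and the excess of right-handed substrate reads 5.66%.

On the next rung, elm loses 13.9% of its substrate in the first 15.0 h and 5.50% in the next equal span. Taken as a pseudo-first-order decay, this gives the working half-life τ, the time in which the rate of substrate loss falls by a factor of two: τ = 11.2 h. Birch reads 13.2 h.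

Elm's excess falls to 1.24% at 30.0 h, a half-life of 11.4 h, so it falls in step with turnover. The weak point is birch, whose last excess of 2.59% does not show that fall.

The slowest rung is the flask time itself, 12.9 working half-lives. Carried forward from elm, midnight's excess reckons to 0.00105%. Spring comes out near zero too, if its smaller catalyst charge leaves τ alone, which is a guess. This reckoning therefore says neither, with both excesses near zero.

The forecast also says neither, but with 2% and 2%, which differs from the reckoning. Its ground: “right-handed substrate feeds left-handed substrate, and a small steady-state excess remains”.

The flasks give neither, with 0% in midnight and 0% in spring, so the forecast stands within its tolerance. Midnight's spent catalyst reaches >99.9% at the end, and the relaxation half-life of the two substrates by their interconversion alone is 0.0933 d, short against 6.0 d. At 3.00 d, τ leaves 1.16% of the turnover, and midnight's working catalyst forms hold 1.45%. The verdict would turn only on a gap above 2 points, yet at elm's last reading time, spring's catalyst charge moves the excess from 0.972% to just 0.317%.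

    partner + free catalyst → spent catalyst (k = 1.06 × 10⁻⁴ /M/s)
    left-handed substrate ⇌ right-handed substrate (k = 4.30 × 10⁻⁵ /s)
    free catalyst + left-handed substrate ⇌ catalyst intermediate A (K = 7.00 /M, k = 0.304 /M/s)
    partner + catalyst intermediate A → free catalyst + left-handed product (k = 0.00135 /M/s)
    partner + catalyst intermediate B → free catalyst + right-handed product (k = 2.44 × 10⁻⁴ /M/s)
    partner + protic impurity → quenched reagent (k = 0.126 /M/s)
    free catalyst + right-handed substrate ⇌ catalyst intermediate B (K = 0.890 /M, k = 0.985 /M/s)

Midnight with 0.025 M of free catalyst, τ held, reckons to 0.00424%. The computed flask holds 0.0477%, more than reckoned, and still below 2 points.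

The runs were computed with made-up constants, noise included.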